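(The readings were computed for substances that don't exist, noise included.)

Early on, read lost starting material as first product: Tuesday's run at 1.50 h holds 19.3% of it and 0% trapped intermediate.

| setting | Wednesday's | Friday's | Tuesday's | flask |
|---|---|---|---|---|
| starting material | 0.40 M | 0.60 M | 0.80 M | 0.80 M |
| coupling partner | 1.2 M | 1.2 M | 1.2 M | 1.20 M |
| capture agent | 0.24 M | 0.24 M | 0.12 M | 0.240 M |
| remark | run made earlier | run made earlier | run made earlier |  |
| time |  |  |  | 20 h |

| run | time / h | first product / % | trapped intermediate / % | bis adduct / % | starting material / % |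
|---|---|---|---|---|---|
| Wednesday's | 1.50 | 19.8 | 0.2 | 0 | 81.1 |
| Wednesday's | 4.00 | 36.5 | 7.0 | 0.6 | 55.9 |
| Wednesday's | 8.00 | 46.9 | 18.3 | 0 | 33.3 |
| Wednesday's | 12.0 | 50.0 | 29.4 | 1.9 | 22.7 |
| Friday's | 3.00 | 30.1 | 5.6 | 0 | 64.8 |
| Friday's | 6.00 | 43.4 | 12.7 | 1.6 | 47.7 |
| Friday's | 10.0 | 49.9 | 21.0 | 0.9 | 29.4 |
| Friday's | 12.0 | 51.6 | 24.0 | 1.8 | 25.1 |
| Tuesday's | 1.50 | 19.3 | 0 | 0 | 79.4 |
| Tuesday's | 4.00 | 38.4 | 3.4 | 0 | 59.1 |
| Tuesday's | 8.00 | 51.7 | 5.5 | 0.5 | 39.3 |
| Tuesday's | 12.0 | 58.8 | 10.9 | 1.3 | 27.5 |

(readings scatter by 1 percentage point)

- a reading or a percentage of bis adduct counts all its forms, free or not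

1. the species that holds most of what was charged as starting material, at 20 h (bis adduct / starting material / trapped intermediate / first product)
2. the largest share itself, whichever of these holds it, in percent of the starting material charged

Late on, turn to the other end. With one capture agent per trapped intermediate, c(capture agent)/c(starting material) = 30.0% is the capture ceiling, the largest share of the charge that this flask can hold as trapped intermediate.

Now join the ends. Tuesday's last starting material, 27.5%, gives a second-order constant of 0.131 M⁻¹ h⁻¹, so expect 15.2% starting material in this flask at 20 h. Put trapped intermediate at its ceiling and bis adduct at Tuesday's last 1.3%; first product then stands near 53.5%, more than either of the others. Add no further capture agent to this flask: a larger charge raises the ceiling, and this reckoning then leaves less for first product.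

The forecast says first product at 53%: “It clearly holds the largest share”.

The flask gives first product at 55.8%, with starting material at 15.6%.

    crystals ⇌ bis adduct, rate k1*(cs1 - [bis adduct]) while solid is left; crystals form when [bis adduct] > cs1 (solubility = 0.170 M, k = 19.0 h⁻¹)
    coupling partner + first product → bis adduct (k = 0.00220 M⁻¹ h⁻¹)
    first product + capture agent → trapped intermediate (k = 0.350 M⁻¹ h⁻¹)
    starting material + coupling partner → first product (k = 0.130 M⁻¹ h⁻¹)
    coupling partner → decomposition product (k = 6.50 × 10⁻⁵ h⁻¹)

This flask keeps 8.9% of its capture agent, and the ceiling times the used part gives 27.3%, against 27.3% trapped intermediate. Take the neighbour with 0.48 M of coupling partner, 0.600 equiv, which makes coupling partner the limiting reagent. Its ceiling stays 30.0%. The same constant gives 54.0% starting material, and that flask holds 54.2%. It keeps 32% of its capture agent, which gives 20.4%, against 20.3% trapped intermediate. There starting material holds the largest share, and first product stands at 25.3%.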